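The numbers in the tables stem from a simulated flask with made-up constants; scatter was added.

A small charge comes first: the third end groups, 0.25 equiv in Wednesday's run. Then come the readings and what is asked.

| flask | first end groups | second end groups | third end groups | remark | time |
|---|---|---|---|---|---|
| Wednesday's | 0.20 M | 1 equiv | 0.25 equiv | run made earlier |  |
| Saturday's | 0.20 M | 0.50 equiv | 0.25 equiv | run made earlier |  |
| Sunday's | 0.20 M | 0.75 equiv | 0.25 equiv | run made earlier |  |
| Thursday's | 0.20 M | 1 equiv | 0.50 equiv | run made earlier |  |
| noon | 0.20 M | 1.00 equiv (in portions, 2, over 10 min) | 0.250 equiv | first portion at the start, last at 10 min | 50 min |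
| summer | 0.20 M | 1.00 equiv (fed, over 10 min) | 0.250 equiv | all else is in the flask from the start; the feed brings no volume worth counting | 50 min |
| dusk | 0.20 M | 1.00 equiv | 0.250 equiv | everything together at the start | 50 min |
| winter | 0.20 M | 1.00 equiv | 0.250 equiv (fed, over 10 min) | all else is in the flask from the start; the feed brings no volume worth counting | 50 min |

| run | time / min | side product / % | links / % | first end groups / % |
|---|---|---|---|---|
| Wednesday's | 6.00 | 62 | 11 | 28 |
| Wednesday's | 12.0 | 77 | 8 | 20 |
| Wednesday's | 20.0 | 81 | 6 | 12 |
| Wednesday's | 25.0 | 86 | 7 | 10 |
| Wednesday's | 30.0 | 86 | 4 | 7 |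
| Saturday's | 2.50 | 28 | 10 | 61 |
| Saturday's | 5.00 | 44 | 10 | 52 |
| Saturday's | 8.00 | 55 | 7 | 39 |
| Saturday's | 15.0 | 63 | 4 | 28 |
| Saturday's | 30.0 | 75 | 0 | 25 |
| Sunday's | 6.00 | 56 | 10 | 35 |
| Sunday's | 12.0 | 69 | 8 | 20 |
| Sunday's | 20.0 | 78 | 3 | 15 |
| Sunday's | 25.0 | 83 | 0 | 14 |
| Sunday's | 30.0 | 82 | 0 | 16 |
| Thursday's | 6.00 | 60 | 9 | 27 |
| Thursday's | 12.0 | 74 | 8 | 18 |
| Thursday's | 20.0 | 80 | 4 | 15 |
| Thursday's | 25.0 | 86 | 0 | 7 |
| Thursday's | 30.0 | 85 | 1 | 12 |

(standard deviation of a reading: 2 percentage points)

- percent here means first end groups units held: one side product counts as two
- what was read earlier has a scatter of 2 percentage points, one standard deviation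

- which flask leads in amount of side product, in percent of the first end groups charged ("all alike" within 1.5 percentage points) (noon / summer / dusk / winter / all alike)
- how much side product is there at the end, in percent of the first end groups charged: noon
- how much side product is there at the end, in percent of the first end groups charged: summer
- how much side product is there at the end, in percent of the first end groups charged: dusk
- how much side product is there at the end, in percent of the first end groups charged: winter

Dusk has Wednesday's charges, so I read Wednesday forward, rung by rung, down to the tail. Let a be the fraction of first end groups still free.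

1. Third end groups. Doubling them to 0.50 equiv in Thursday's run gave side product 85% against 86% at 30.0 min, inside the scatter of 2 percentage points. I see no effect to carry, so I expect winter to match dusk.

2. Links. From 20.0 min on, Wednesday's links stand at about 0.586 of a, and I freeze that ratio.

3. Second end groups. At 25.0 min, Wednesday's side product and links hold 50.0% of them, and the side product still to come needs 7.00%. I take the unread rest as free, which is an assumption, and freeze them too.

4. The tail. With both frozen, links follow a, and I take side product to form from first end groups plus links, so the loss goes as a squared: a second-order decay. The inverse of a then climbs steadily, and the climb per minute is the tail slope, read as 0.385 /min between 12.0 min and 25.0 min. At 25.0 min the tail's time is 26.0 min, longer than the 10 min feed.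

5. My reckoning. For dusk, a reaches 5.10% at 50 min, so side product is 91.9%. In noon and summer the second end groups arrive on average 5.00 min late, which I reckon costs 0.79 points, under the margin. I say the flasks are alike.

The forecast differs: it names summer, with noon 93.5%, summer 95%, dusk 92% and winter 92%, holding that “spreading the dose should help slightly”.

The flasks give noon 91.9%, summer 92.0%, dusk 92.5% and winter 92.4%: all alike.

    first end groups + second end groups ⇌ links (K = 3.60 /M, k = 0.263 /M/s)
    second end groups + third end groups → links of the second sort (k = 0.0134 /M/s)
    first end groups + links → side product (k = 0.0538 /M/s)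
    2 third end groups → homo dimer (k = 0.138 /M/s)

Dusk stands 0.50 points above summer, against the 0.79 points reckoned from the tail slope. In noon at 50.0 min, links have a half-life of 18 min by the side-product step, longer than the 3.7 min of second end groups by the forward step alone, and links stand at 2.07% beside first end groups at 6.01%. Carrying 0.385 /min and the frozen ratio of 0.586 on from there for 450 min more gives noon side product of 99.2%, and noon left that long stands at 99.2%.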